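The C3–C4 ethano bridge of the dihydropyran ring links arene carbon C4a to the oxygenated quaternary stereocentre C2, and the plan rests on it. A vinylboronate serves as an ethane-1,2-diyl dianion. In one flask the α-lithiated (R)-triisopropylbenzoate of the farnesylacetone-derived carbinol (C2 with reversed polarity) captures it and a stereospecific 1,2-metallate shift forms C3–C2. Hydroboration and Suzuki–Miyaura coupling of the vinyl terminus with an iodinated trimethylhydroquinone dimethyl ether then form C4–C4a, and oxidative work-up gives the (R)-tertiary alcohol. The precursor is an acyclic secondary ester, not a chroman. Quinone formation and ketalisation–reduction close the pyran ring at O1–C8a without touching C2.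

Key step: step 4

Assumption: (5E,9E)-farnesylacetone, 1,4-dimethoxy-2,3,5-trimethylbenzene and the neopentyl glycol ester of vinylboronic acid are taken as catalogue compounds of the stated isomeric purity.

Step 1
Reactants: 1 (5E,9E)-6,10,14-trimethylpentadeca-5,9,13-trien-2-one ((E,E)-farnesylacetone)
Product: 2 (2S,5E,9E)-6,10,14-trimethylpentadeca-5,9,13-trien-2-ol
Conditions: (S)-selective alcohol dehydrogenase (ADH-A, Rhodococcus ruber), NADH (cat.), iPrOH, phosphate buffer pH 7.5, 30 °C
Reagents that add atoms: none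
Why: Enzymatic ketone reduction (biocatalytic transfer hydrogenation) should deliver the NADH hydride to the re face of the methyl ketone, which sets C2 as (S) by enzyme control, while isopropanol regenerates the cofactor and the remote trisubstituted alkenes stay untouched.

Step 2
Reactants: 2 (2S,5E,9E)-6,10,14-trimethylpentadeca-5,9,13-trien-2-ol; 3 2,4,6-triisopropylbenzoic acid
Product: 4 (2R,5E,9E)-6,10,14-trimethylpentadeca-5,9,13-trien-2-yl 2,4,6-triisopropylbenzoate
Conditions: PPh3, DIAD, THF, 0 °C → rt
Reagents that add atoms: none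
Why: Mitsunobu esterification proceeds by SN2 displacement of the oxyphosphonium by the carboxylate, so C2 should be inverted cleanly to (R) while the hindered benzoate needed for directed lithiation is installed.

Step 3
Reactants: 5 1,4-dimethoxy-2,3,5-trimethylbenzene
Product: 6 1-iodo-2,5-dimethoxy-3,4,6-trimethylbenzene
Conditions: N-iodosuccinimide, CF3CO2H (cat.), MeCN, rt
Reagents that add atoms: N-iodosuccinimide, O=C1CCC(=O)N1I
Why: Electrophilic aromatic iodination can only occur at the single unsubstituted position of the electron-rich, penta-substituted ring.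

Step 4
Reactants: 4 (2R,5E,9E)-6,10,14-trimethylpentadeca-5,9,13-trien-2-yl 2,4,6-triisopropylbenzoate; 7 5,5-dimethyl-2-vinyl-1,3,2-dioxaborinane; 6 1-iodo-2,5-dimethoxy-3,4,6-trimethylbenzene
Product: 13 (3R,6E,10E)-1-(2,5-dimethoxy-3,4,6-trimethylphenyl)-3,7,11,15-tetramethylhexadeca-6,10,14-trien-3-ol, via α-lithiated ester 8 (not isolated), via boronate complex 9 (not isolated), via tertiary allylic boronate 10 (not isolated), via 9-BBN adduct 11 (not isolated), via arylated boronate 12 (not isolated)
Conditions: sBuLi, TMEDA, cyclopentyl methyl ether, −60 °C; 7, −60 → 50 °C; solvent switch to THF, 9-BBN, rt; 6, PdCl2(dppf) (cat.), K3PO4 (aq), 60 °C; NaOH, H2O2, 0 °C → rt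
Reagents that add atoms: hydrogen peroxide, OO
Why: The benzoate carbonyl directs sBuLi/TMEDA to remove the C2 proton with retention, the configurationally stable carbanion 8 is trapped at boron with retention to give 9, and on warming the vinyl group shifts from boron to C2 anti to the departing carboxylate (1,2-metallate rearrangement, inversion at C2), which forms C3–C2 in 10. 9-BBN then adds to the terminal vinyl carbon and B-alkyl Suzuki–Miyaura coupling of 11 with 6 forms C4–C4a, after which oxidative work-up converts the tertiary C–B bond of 12 into C–OH with retention. The closest known reaction types are the lithiation–borylation of secondary alkyl triisopropylbenzoates to tertiary boronic esters and the hydroboration/B-alkyl Suzuki–Miyaura coupling, here run consecutively in one flask. No ring is closed. The stereocentre C2 is controlled by the (R) carbinol carbon of 4 through a stereospecific sequence (retention, retention, inversion, retention), so 13 should be (R). The step needs α- over allylic deprotonation (secured by complex-induced proximity to the ester carbonyl), vinyl over trisubstituted-alkene hydroboration (secured by the steric demand of 9-BBN) and coupling at C4 only (secured by the inertness of the tertiary boronate toward transmetallation).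

Step 5
Reactants: 13 (3R,6E,10E)-1-(2,5-dimethoxy-3,4,6-trimethylphenyl)-3,7,11,15-tetramethylhexadeca-6,10,14-trien-3-ol
Product: 14 2-[(3R,6E,10E)-3-hydroxy-3,7,11,15-tetramethylhexadeca-6,10,14-trien-1-yl]-3,5,6-trimethylcyclohexa-2,5-diene-1,4-dione
Conditions: (NH4)2Ce(NO3)6, MeCN/H2O, 0 °C
Reagents that add atoms: water, O
Why: Oxidative demethylation of the hydroquinone dimethyl ether by two one-electron oxidations with tetravalent cerium and attack of water should give the para-quinone, a reaction type that tolerates tertiary alcohols and isolated trisubstituted alkenes in polyprenyl quinone chemistry.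

Step 6
Reactants: 14 2-[(3R,6E,10E)-3-hydroxy-3,7,11,15-tetramethylhexadeca-6,10,14-trien-1-yl]-3,5,6-trimethylcyclohexa-2,5-diene-1,4-dione
Product: 16 (2R)-2,5,7,8-tetramethyl-2-[(3E,7E)-4,8,12-trimethyltrideca-3,7,11-trien-1-yl]-3,4-dihydro-2H-chromen-6-ol, via tocotrienone methyl ketal 15 (not isolated)
Conditions: HC(OMe)3, MeOH, pyridinium p-toluenesulfonate (cat.), rt; then L-ascorbic acid, MeOH/H2O, rt
Reagents that add atoms: none
Why: Acid-catalysed ketalisation should add the tertiary hydroxyl to the neighbouring quinone carbonyl C8a (six-membered ring, O1–C8a bond), and two-electron reduction of the 8a-methoxy ketal by ascorbic acid expels methanol and aromatises the ring, so the C2–O bond is never broken and the (R) configuration is kept.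

Compound list
1 | (5E,9E)-6,10,14-trimethylpentadeca-5,9,13-trien-2-one | CC(C)=CCC/C(C)=C/CC/C(C)=C/CCC(C)=O | starting material
2 | (2S,5E,9E)-6,10,14-trimethylpentadeca-5,9,13-trien-2-ol | CC(C)=CCC/C(C)=C/CC/C(C)=C/CC[C@H](C)O | intermediate
3 | 2,4,6-triisopropylbenzoic acid | CC(C)c1cc(C(C)C)c(C(=O)O)c(C(C)C)c1 | starting material
4 | (2R,5E,9E)-6,10,14-trimethylpentadeca-5,9,13-trien-2-yl 2,4,6-triisopropylbenzoate | CC(C)=CCC/C(C)=C/CC/C(C)=C/CC[C@@H](C)OC(=O)c1c(C(C)C)cc(C(C)C)cc1C(C)C | intermediate
5 | 1,4-dimethoxy-2,3,5-trimethylbenzene | COc1cc(C)c(OC)c(C)c1C | starting material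
6 | 1-iodo-2,5-dimethoxy-3,4,6-trimethylbenzene | COc1c(C)c(C)c(OC)c(I)c1C | intermediate
7 | 5,5-dimethyl-2-vinyl-1,3,2-dioxaborinane | C=CB1OCC(C)(C)CO1 | starting material
8 | (2R,5E,9E)-2-lithio-6,10,14-trimethylpentadeca-5,9,13-trien-2-yl 2,4,6-triisopropylbenzoate | CC(C)=CCC/C(C)=C/CC/C(C)=C/CC[C@@]([Li])(C)OC(=O)c1c(C(C)C)cc(C(C)C)cc1C(C)C | intermediate
9 | lithium boronate complex of 8 and 7 (boron bound to the (R)-configured C2, to vinyl and to the neopentyl glycolate; benzoate still on C2) | [Li+].CC(C)=CCC/C(C)=C/CC/C(C)=C/CC[C@@]([B-]1(C=C)OCC(C)(C)CO1)(C)OC(=O)c1c(C(C)C)cc(C(C)C)cc1C(C)C | intermediate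
10 | 5,5-dimethyl-2-[(3S,6E,10E)-3,7,11,15-tetramethylhexadeca-1,6,10,14-tetraen-3-yl]-1,3,2-dioxaborinane | CC(C)=CCC/C(C)=C/CC/C(C)=C/CC[C@](B1OCC(C)(C)CO1)(C)C=C | intermediate
11 | 9-[(3R,6E,10E)-3-(5,5-dimethyl-1,3,2-dioxaborinan-2-yl)-3,7,11,15-tetramethylhexadeca-6,10,14-trien-1-yl]-9-borabicyclo[3.3.1]nonane | CC(C)=CCC/C(C)=C/CC/C(C)=C/CC[C@](B1OCC(C)(C)CO1)(C)CCB1C2CCCC1CCC2 | intermediate
12 | 2-[(3S,6E,10E)-1-(2,5-dimethoxy-3,4,6-trimethylphenyl)-3,7,11,15-tetramethylhexadeca-6,10,14-trien-3-yl]-5,5-dimethyl-1,3,2-dioxaborinane | CC(C)=CCC/C(C)=C/CC/C(C)=C/CC[C@](B1OCC(C)(C)CO1)(C)CCc1c(OC)c(C)c(C)c(OC)c1C | intermediate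
13 | (3R,6E,10E)-1-(2,5-dimethoxy-3,4,6-trimethylphenyl)-3,7,11,15-tetramethylhexadeca-6,10,14-trien-3-ol | CC(C)=CCC/C(C)=C/CC/C(C)=C/CC[C@](O)(C)CCc1c(OC)c(C)c(C)c(OC)c1C | intermediate
14 | 2-[(3R,6E,10E)-3-hydroxy-3,7,11,15-tetramethylhexadeca-6,10,14-trien-1-yl]-3,5,6-trimethylcyclohexa-2,5-diene-1,4-dione | CC(C)=CCC/C(C)=C/CC/C(C)=C/CC[C@](O)(C)CCC1=C(C)C(=O)C(C)=C(C)C1=O | intermediate
15 | (2R)-8a-methoxy-2,5,7,8-tetramethyl-2-[(3E,7E)-4,8,12-trimethyltrideca-3,7,11-trien-1-yl]-3,4-dihydro-2H-chromen-6(8aH)-one (both C8a epimers) | CC(C)=CCC/C(C)=C/CC/C(C)=C/CC[C@]1(C)CCC2=C(C)C(=O)C(C)=C(C)C2(OC)O1 | intermediate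
16 | (2R)-2,5,7,8-tetramethyl-2-[(3E,7E)-4,8,12-trimethyltrideca-3,7,11-trien-1-yl]-3,4-dihydro-2H-chromen-6-ol ((R)-α-tocotrienol) | CC(C)=CCC/C(C)=C/CC/C(C)=C/CC[C@]1(C)CCc2c(C)c(O)c(C)c(C)c2O1 | target

Total step count: 6. Longest linear sequence: 5 steps (steps 1, 2, 4, 5, 6).

Steps most likely to fail

1. Step 4. The α-lithiation of the hindered ester may be incomplete or compete with allylic deprotonation, boronate formation at the tertiary carbanion may be reversible, and material may be lost over the in-flask stages. The fallback builds the tertiary carbinol by ylide chemistry instead. It sets out from 1: catalytic asymmetric Corey–Chaykovsky epoxidation with dimethylsulfoxonium methylide (from Me3S(O)I and NaH) under lanthanum trilithium tris(binaphthoxide), LaLi3(C20H12O2)3, in the binaphthol enantiomer that delivers the (R)-epoxide, with a triarylphosphine oxide additive (THF, molecular sieves, rt), should give (R)-2-methyl-2-[(3E,7E)-4,8,12-trimethyltrideca-3,7,11-trien-1-yl]oxirane F1. More ylide at 45 °C in the same flask should expand it to (R)-2-methyl-2-[(3E,7E)-4,8,12-trimethyltrideca-3,7,11-trien-1-yl]oxetane F2. (2,5-Dimethoxy-3,4,6-trimethylphenyl)lithium F3, made from 6 with nBuLi at −78 °C, should then open F2 at its CH2–O carbon in the presence of BF3·OEt2 and give 13, where the route is rejoined.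

2. Step 6. Ketalisation of the hindered quinone carbonyl may stay incomplete or revert by hydrolysis before the reduction, so that ring-open material results. The fallback reverses the order of events. It sets out from 14: reduction with Na2S2O4 (THF/H2O) should give the hydroquinone 2-[(3R,6E,10E)-3-hydroxy-3,7,11,15-tetramethylhexadeca-6,10,14-trien-1-yl]-3,5,6-trimethylbenzene-1,4-diol F4. Acid-catalysed cyclodehydration of F4 (p-toluenesulfonic acid, cat., toluene, 40 °C), in which the tertiary hydroxyl replaces the ring hydroxyl at C8a through the keto tautomer of the hydroquinone so that C2 is retained, should give 16 directly.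

3. Step 1. The lipophilic C18 ketone may be converted poorly in the aqueous enzyme system, or enantioselectivity may be insufficient. The fallback is a resolution. It sets out from 1: NaBH4 (MeOH, 0 °C) should give racemic 6,10,14-trimethylpentadeca-5,9,13-trien-2-ol F5. Kinetic resolution with Candida antarctica lipase B and vinyl acetate (hexane, rt) should acylate the (R)-enantiomer to (2R,5E,9E)-6,10,14-trimethylpentadeca-5,9,13-trien-2-yl acetate F6 and leave the (S)-alcohol 2, where the route is rejoined after chromatographic separation.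

Further compounds
F1 | step 4 | (R)-2-methyl-2-[(3E,7E)-4,8,12-trimethyltrideca-3,7,11-trien-1-yl]oxirane | CC(C)=CCC/C(C)=C/CC/C(C)=C/CC[C@]1(C)CO1
F2 | step 4 | (R)-2-methyl-2-[(3E,7E)-4,8,12-trimethyltrideca-3,7,11-trien-1-yl]oxetane | CC(C)=CCC/C(C)=C/CC/C(C)=C/CC[C@]1(C)CCO1
F3 | step 4 | (2,5-dimethoxy-3,4,6-trimethylphenyl)lithium | [Li]c1c(OC)c(C)c(C)c(OC)c1C
F4 | step 6 | 2-[(3R,6E,10E)-3-hydroxy-3,7,11,15-tetramethylhexadeca-6,10,14-trien-1-yl]-3,5,6-trimethylbenzene-1,4-diol | CC(C)=CCC/C(C)=C/CC/C(C)=C/CC[C@](O)(C)CCc1c(O)c(C)c(C)c(O)c1C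
F5 | step 1 | racemic (5E,9E)-6,10,14-trimethylpentadeca-5,9,13-trien-2-ol | CC(C)=CCC/C(C)=C/CC/C(C)=C/CCC(C)O
F6 | step 1 | (2R,5E,9E)-6,10,14-trimethylpentadeca-5,9,13-trien-2-yl acetate | CC(C)=CCC/C(C)=C/CC/C(C)=C/CC[C@@H](C)OC(C)=O
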